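**Retrosynthetic overview**

- The target is a diarylmethane of two acylphloroglucinols. Ring A is counted from the butyryl-bearing carbon: position 1 C-butyryl, position 2 C–OH, position 3 C–CH3, position 4 C–OCH3, position 5 C–CH2 (bridge), position 6 C–OH. Ring B is counted from the bridge-bearing carbon: position 3 C–CH3, position 5 C-acetyl, positions 2, 4 and 6 C–OH.
- Feature on which the plan rests: in ring A the methoxy carbon (position 4) sits between the methyl carbon (position 3) and the bridge carbon (position 5), and is meta to the hydroxyl at position 6. A 1-methoxyalkyne joined to a methyl(vinyl)ketene gives exactly this pattern.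
- Key disconnection: the ring A bonds between positions 5 and 6, positions 3 and 4, and positions 1 and 6. Ring A comes from 3-(benzyloxy)-2-methylcyclobut-2-en-1-one (supplying positions 6, 3, 2 and 1) and a methoxyalkyne that carries protected ring B on its propargylic carbon (supplying positions 5 and 4).
- Last disconnections: the four O-benzyl groups, the ring B acetyl (from a bromide at position 5 of ring B by Stille coupling) and the ring A butyryl (from the C–H at position 1 by ortho-formylation, Grignard addition and oxidation). The cyclobutenone comes from methylketene and ethoxyacetylene. The alkyne comes from 2-methylphloroglucinol by benzylation, formylation, bromination, reduction, bromide formation and alkylation of lithium methoxyacetylide.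
- Ring order: ring B is bought (2-methylphloroglucinol). The four-membered ring is made in step 1 and opened in step 11. Ring A is the only ring built, in step 11.

Key step: step 11

Remark on the chemistry: the target has no stereocentre; three transient intermediates are racemic and their stereocentres are erased later. Ring B carries a bromine at its position 5 from step 6 to step 15. It fills the only free ring B carbon, so the labile benzylic bromide cannot alkylate itself, and the C–H at position 1 of ring A is the only nucleophilic aromatic C–H after the annulation. It is later exchanged for the acetyl group under neutral conditions.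

**Route**

Step 1
Reactants: 1 propionyl chloride; 2 ethoxyacetylene
Product: 4 3-ethoxy-4-methylcyclobut-2-en-1-one (racemic), via methylketene 3 (not isolated)
Conditions: Et3N (slow addition), Et2O, 0 °C to rt
Reagents that add atoms: none
Why: Ketene–ynol ether (2+2) cycloaddition, in which the unsubstituted nucleophilic alkyne carbon attacks the carbonyl carbon of methylketene (set free from 1 by dehydrochlorination), placing ethoxy at position 3 and methyl at position 4 of the four-membered ring; the stereocentre at position 4 forms racemic and is lost in step 2.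

Step 2
Reactants: 4 3-ethoxy-4-methylcyclobut-2-en-1-one
Product: 5 3-hydroxy-2-methylcyclobut-2-en-1-one
Conditions: 1 M aq HCl, THF, rt
Reagents that add atoms: water, O
Why: Acid hydrolysis of the vinylogous ester should give 2-methylcyclobutane-1,3-dione, which rests as its more substituted enol 5; cold dilute acid is used because hot nucleophilic media open the strained dione.

Step 3
Reactants: 5 3-hydroxy-2-methylcyclobut-2-en-1-one
Product: 6 3-(benzyloxy)-2-methylcyclobut-2-en-1-one
Conditions: BnOH, PPh3, DIAD, THF, 0 °C to rt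
Reagents that add atoms: benzyl alcohol, OCc1ccccc1
Why: Mitsunobu O-alkylation of the strongly acidic enol (a vinylogous acid) avoids the C-benzylation at the methyl-bearing carbon expected with benzyl halide and base, and the two oxygens of the delocalised anion are equivalent, so one enol ether should form.

Step 4
Reactants: 7 2-methylphloroglucinol
Product: 8 1,3,5-tris(benzyloxy)-2-methylbenzene
Conditions: BnBr, K2CO3, DMF, rt to 50 °C, under Ar
Reagents that add atoms: benzyl bromide, BrCc1ccccc1
Why: Williamson ether synthesis in a dipolar aprotic solvent, which favours O- over C-benzylation of the phloroglucinol anion; C-benzylated by-products are removed by chromatography.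

Step 5
Reactants: 8 1,3,5-tris(benzyloxy)-2-methylbenzene
Product: 10 2,4,6-tris(benzyloxy)-3-methylbenzaldehyde, via iminium chloride 9 (not isolated)
Conditions: POCl3, DMF, 0 °C to rt; then ice-water, NaOAc
Reagents that add atoms: N,N-dimethylformamide, CN(C)C=O; water, O
Why: Vilsmeier–Haack formylation of a trialkoxybenzene at one of its two equivalent free positions; the formyl group deactivates the ring, so substitution should stop after one formylation.

Step 6
Reactants: 10 2,4,6-tris(benzyloxy)-3-methylbenzaldehyde
Product: 11 2,4,6-tris(benzyloxy)-3-bromo-5-methylbenzaldehyde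
Conditions: NBS, MeCN, 0 °C to rt, dark
Reagents that add atoms: N-bromosuccinimide, O=C1CCC(=O)N1Br
Why: Electrophilic aromatic bromination at the only remaining ring C–H, which is ortho to two and para to one benzyloxy group; exclusion of light suppresses radical bromination of the benzylic CH2 groups.

Step 7
Reactants: 11 2,4,6-tris(benzyloxy)-3-bromo-5-methylbenzaldehyde
Product: 12 [2,4,6-tris(benzyloxy)-3-bromo-5-methylphenyl]methanol
Conditions: NaBH4, THF–MeOH, 0 °C
Reagents that add atoms: none
Why: Borohydride reduction of an aryl aldehyde; the aryl bromide and benzyl ethers are inert.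

Step 8
Reactants: 12 [2,4,6-tris(benzyloxy)-3-bromo-5-methylphenyl]methanol
Product: 13 1,3,5-tris(benzyloxy)-2-bromo-4-(bromomethyl)-6-methylbenzene
Conditions: PBr3 (0.4 equiv), pyridine (cat.), Et2O, −10 °C; cold aq NaHCO3 wash; used at once
Reagents that add atoms: phosphorus tribromide, BrP(Br)Br
Why: Conversion of a benzylic alcohol to the bromide with PBr3; the fully substituted ring cannot undergo Friedel–Crafts self-alkylation, and the ionisable bromide is kept cold and taken directly into step 10.

Step 9
Reactants: 14 chloroacetaldehyde dimethyl acetal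
Product: 16 methoxyacetylene, via sodium methoxyacetylide 15 (not isolated)
Conditions: NaNH2 (3.1 equiv), liq. NH3, −33 °C; NH3 evaporated; cold sat. aq NH4Cl; distilled into THF at −78 °C
Reagents that add atoms: none
Why: Base-induced loss of methanol and then HCl from the chloroacetal (the classical alkoxyacetylene synthesis) gives the acetylide, which is protonated and the volatile alkyne collected amine-free in THF.

Step 10
Reactants: 16 methoxyacetylene; 13 1,3,5-tris(benzyloxy)-2-bromo-4-(bromomethyl)-6-methylbenzene
Product: 18 1,3,5-tris(benzyloxy)-2-bromo-4-(3-methoxyprop-2-yn-1-yl)-6-methylbenzene, via lithium methoxyacetylide 17 (not isolated)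
Conditions: n-BuLi (slight deficit to 16), THF, −78 °C; then 13, DMPU, −78 to 0 °C; Et3N-deactivated silica
Reagents that add atoms: none
Why: Bimolecular nucleophilic substitution of a reactive benzylic bromide that has no β-hydrogen by a lithium alkoxyacetylide; keeping n-BuLi in deficit avoids bromine–lithium exchange at the aryl bromide, and the absence of amines avoids N-benzylation.

Step 11
Reactants: 6 3-(benzyloxy)-2-methylcyclobut-2-en-1-one; 18 1,3,5-tris(benzyloxy)-2-bromo-4-(3-methoxyprop-2-yn-1-yl)-6-methylbenzene
Product: 23 5-(benzyloxy)-3-methoxy-4-methyl-2-{[2,4,6-tris(benzyloxy)-3-bromo-5-methylphenyl]methyl}phenol, via vinylketene 19 (not isolated), via vinylcyclobutenone 20 (not isolated), via dienylketene 21 (not isolated), via cyclohexadienone 22 (not isolated)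
Conditions: 6 (1.3 equiv), degassed toluene, 110 °C, sealed vessel; then KOH, MeOH, rt
Reagents that add atoms: none
Why: Danheiser-type benzannulation: thermal 4π-electrocyclic opening of 6 gives (1-benzyloxyvinyl)(methyl)ketene 19, whose ketene C=C adds (2+2) to ynol ether 18 to give the 4-vinylcyclobutenone 20; a second, reversible 4π opening gives dienylketene 21, of which the isomer with ketene and vinyl group cis closes ring A by thermal 6π-electrocyclisation (bond between positions 1 and 6 of ring A) to dienone 22, which tautomerises to phenol 23. The closest known reaction type is the thermal annulation of cyclobutenones with 1-alkoxyalkynes to resorcinol monoethers; the 3-alkoxy donor is expected to make ring opening slower than for alkylcyclobutenones, hence 110 °C. Ring A is closed by electrocyclisation after the bonds between positions 5 and 6 and between positions 3 and 4 are made in the (2+2) step; the product has no stereocentre, and the quaternary centre of racemic 20 is lost on ring opening. The selectivity needed is the orientation of the (2+2) step, which the polarisation of the ynol ether secures: its β-carbon, the one carrying the ArCH2 group, is the nucleophilic end and joins the ketene carbonyl carbon (the future position 6), leaving the oxygen-bearing carbon to bond to the methyl-bearing ketene carbon, so OCH3 lands on position 4 between the methyl at position 3 and the bridge at position 5. A methoxy group cannot undergo the retro-ene loss of alkene that limits higher alkoxyalkynes at this temperature, and the aryl bromide and benzyl ethers are thermally inert. The KOH/MeOH treatment returns any phenol acylated by excess ketene.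

Step 12
Reactants: 23 5-(benzyloxy)-3-methoxy-4-methyl-2-{[2,4,6-tris(benzyloxy)-3-bromo-5-methylphenyl]methyl}phenol
Product: 24 6-(benzyloxy)-2-hydroxy-4-methoxy-5-methyl-3-{[2,4,6-tris(benzyloxy)-3-bromo-5-methylphenyl]methyl}benzaldehyde
Conditions: MgCl2, Et3N, paraformaldehyde, THF, reflux; then 1 M aq HCl
Reagents that add atoms: paraformaldehyde (as formaldehyde), C=O
Why: Magnesium-mediated ortho-formylation of a phenol (Casnati–Skattebøl reaction), in which the magnesium phenoxide delivers formaldehyde only to a carbon ortho to the free hydroxyl at position 6 of ring A, and position 1 is the only such carbon bearing hydrogen.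

Step 13
Reactants: 24 6-(benzyloxy)-2-hydroxy-4-methoxy-5-methyl-3-{[2,4,6-tris(benzyloxy)-3-bromo-5-methylphenyl]methyl}benzaldehyde
Product: 25 3-(benzyloxy)-2-(1-hydroxybutyl)-5-methoxy-4-methyl-6-{[2,4,6-tris(benzyloxy)-3-bromo-5-methylphenyl]methyl}phenol (racemic)
Conditions: n-PrMgCl (3 equiv), THF, −20 to 0 °C; aq NH4Cl
Reagents that add atoms: n-propylmagnesium chloride, CCC[Mg]Cl
Why: Grignard addition to the salicylaldehyde after deprotonation of the phenol by the first equivalent; the new carbinol stereocentre is not controlled (racemic) and is removed in step 14, and the electron-rich aryl bromide should not exchange with an alkyl Grignard reagent at this temperature.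

Step 14
Reactants: 25 3-(benzyloxy)-2-(1-hydroxybutyl)-5-methoxy-4-methyl-6-{[2,4,6-tris(benzyloxy)-3-bromo-5-methylphenyl]methyl}phenol
Product: 26 1-[6-(benzyloxy)-2-hydroxy-4-methoxy-5-methyl-3-{[2,4,6-tris(benzyloxy)-3-bromo-5-methylphenyl]methyl}phenyl]butan-1-one
Conditions: activated MnO2 (excess), CH2Cl2, rt
Reagents that add atoms: none
Why: MnO2 oxidation of a benzylic alcohol to the aryl ketone, which is stabilised by the hydrogen bond to the neighbouring ring A hydroxyl; the reagent is mild enough to leave the benzyl ethers and the diarylmethane CH2 alone.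

Step 15
Reactants: 26 1-[6-(benzyloxy)-2-hydroxy-4-methoxy-5-methyl-3-{[2,4,6-tris(benzyloxy)-3-bromo-5-methylphenyl]methyl}phenyl]butan-1-one
Product: 28 1-[3-{[3-acetyl-2,4,6-tris(benzyloxy)-5-methylphenyl]methyl}-6-(benzyloxy)-2-hydroxy-4-methoxy-5-methylphenyl]butan-1-one, via enol ether 27 (not isolated)
Conditions: tributyl(1-ethoxyvinyl)stannane, Pd(P(t-Bu)3)2 (zerovalent palladium, 5–10 mol%), CsF, 1,4-dioxane, 90 °C; then 1 M aq HCl, THF, rt
Reagents that add atoms: tributyl(1-ethoxyvinyl)stannane, CCCC[Sn](CCCC)(CCCC)C(=C)OCC; water, O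
Why: Stille coupling of the aryl bromide with an acetyl-anion equivalent, using a bulky electron-rich phosphine and fluoride activation to handle the two ortho substituents, followed by mild hydrolysis of the enol ether; this installs the acetyl group at position 5 of ring B without acid strong enough to cleave the diarylmethane bridge.

Step 16
Reactants: 28 1-[3-{[3-acetyl-2,4,6-tris(benzyloxy)-5-methylphenyl]methyl}-6-(benzyloxy)-2-hydroxy-4-methoxy-5-methylphenyl]butan-1-one
Product: 29 1-{3-[(3-acetyl-2,4,6-trihydroxy-5-methylphenyl)methyl]-2,6-dihydroxy-4-methoxy-5-methylphenyl}butan-1-one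
Conditions: H2 (1 atm), 10% Pd/C, EtOAc–MeOH, rt
Reagents that add atoms: none
Why: Catalytic hydrogenolysis of the four aryl benzyl ethers under neutral conditions, where the hydrogen-bonded aryl ketones, the methyl ether and the acid- and base-labile methylene bridge should survive.

**Compound list**

1 | propionyl chloride | CCC(=O)Cl | starting material
2 | ethoxyacetylene | C#COCC | starting material
3 | methylketene | CC=C=O | intermediate (not isolated)
4 | 3-ethoxy-4-methylcyclobut-2-en-1-one (racemic) | CCOC1=CC(=O)C1C | intermediate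
5 | 3-hydroxy-2-methylcyclobut-2-en-1-one (enol of 2-methylcyclobutane-1,3-dione) | CC1=C(O)CC1=O | intermediate
6 | 3-(benzyloxy)-2-methylcyclobut-2-en-1-one | CC1=C(OCc2ccccc2)CC1=O | intermediate
7 | 2-methylphloroglucinol | Cc1c(O)cc(O)cc1O | starting material
8 | 1,3,5-tris(benzyloxy)-2-methylbenzene | Cc1c(OCc2ccccc2)cc(OCc2ccccc2)cc1OCc1ccccc1 | intermediate
9 | [2,4,6-tris(benzyloxy)-3-methylbenzylidene]dimethyliminium chloride | C[N+](C)=Cc1c(OCc2ccccc2)cc(OCc2ccccc2)c(C)c1OCc1ccccc1.[Cl-] | intermediate (not isolated)
10 | 2,4,6-tris(benzyloxy)-3-methylbenzaldehyde | O=Cc1c(OCc2ccccc2)cc(OCc2ccccc2)c(C)c1OCc1ccccc1 | intermediate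
11 | 2,4,6-tris(benzyloxy)-3-bromo-5-methylbenzaldehyde | O=Cc1c(OCc2ccccc2)c(Br)c(OCc2ccccc2)c(C)c1OCc1ccccc1 | intermediate
12 | [2,4,6-tris(benzyloxy)-3-bromo-5-methylphenyl]methanol | OCc1c(OCc2ccccc2)c(Br)c(OCc2ccccc2)c(C)c1OCc1ccccc1 | intermediate
13 | 1,3,5-tris(benzyloxy)-2-bromo-4-(bromomethyl)-6-methylbenzene | BrCc1c(OCc2ccccc2)c(Br)c(OCc2ccccc2)c(C)c1OCc1ccccc1 | intermediate
14 | chloroacetaldehyde dimethyl acetal | COC(CCl)OC | starting material
15 | sodium methoxyacetylide | [Na+].[C-]#COC | intermediate (not isolated)
16 | methoxyacetylene | C#COC | intermediate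
17 | lithium methoxyacetylide | [Li+].[C-]#COC | intermediate (not isolated)
18 | 1,3,5-tris(benzyloxy)-2-bromo-4-(3-methoxyprop-2-yn-1-yl)-6-methylbenzene | COC#CCc1c(OCc2ccccc2)c(Br)c(OCc2ccccc2)c(C)c1OCc1ccccc1 | intermediate
19 | 3-(benzyloxy)-2-methylbuta-1,3-dien-1-one, the (1-benzyloxyvinyl)(methyl)ketene | C=C(OCc1ccccc1)C(C)=C=O | intermediate (not isolated)
20 | 4-[1-(benzyloxy)ethenyl]-3-methoxy-4-methyl-2-{[2,4,6-tris(benzyloxy)-3-bromo-5-methylphenyl]methyl}cyclobut-2-en-1-one (racemic) | COC1=C(Cc2c(OCc3ccccc3)c(Br)c(OCc3ccccc3)c(C)c2OCc2ccccc2)C(=O)C1(C)C(=C)OCc1ccccc1 | intermediate (not isolated)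
21 | (3E)-5-(benzyloxy)-3-methoxy-4-methyl-2-{[2,4,6-tris(benzyloxy)-3-bromo-5-methylphenyl]methyl}hexa-1,3,5-trien-1-one | O=C=C(Cc1c(OCc2ccccc2)c(Br)c(OCc2ccccc2)c(C)c1OCc1ccccc1)/C(OC)=C(/C)C(=C)OCc1ccccc1 | intermediate (not isolated)
22 | 5-(benzyloxy)-3-methoxy-4-methyl-2-{[2,4,6-tris(benzyloxy)-3-bromo-5-methylphenyl]methyl}cyclohexa-2,4-dien-1-one | O=C1CC(OCc2ccccc2)=C(C)C(OC)=C1Cc1c(OCc2ccccc2)c(Br)c(OCc2ccccc2)c(C)c1OCc1ccccc1 | intermediate (not isolated)
23 | 5-(benzyloxy)-3-methoxy-4-methyl-2-{[2,4,6-tris(benzyloxy)-3-bromo-5-methylphenyl]methyl}phenol | Oc1cc(OCc2ccccc2)c(C)c(OC)c1Cc1c(OCc2ccccc2)c(Br)c(OCc2ccccc2)c(C)c1OCc1ccccc1 | intermediate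
24 | 6-(benzyloxy)-2-hydroxy-4-methoxy-5-methyl-3-{[2,4,6-tris(benzyloxy)-3-bromo-5-methylphenyl]methyl}benzaldehyde | O=Cc1c(O)c(Cc2c(OCc3ccccc3)c(Br)c(OCc3ccccc3)c(C)c2OCc2ccccc2)c(OC)c(C)c1OCc1ccccc1 | intermediate
25 | 3-(benzyloxy)-2-(1-hydroxybutyl)-5-methoxy-4-methyl-6-{[2,4,6-tris(benzyloxy)-3-bromo-5-methylphenyl]methyl}phenol (racemic) | CCCC(O)c1c(O)c(Cc2c(OCc3ccccc3)c(Br)c(OCc3ccccc3)c(C)c2OCc2ccccc2)c(OC)c(C)c1OCc1ccccc1 | intermediate
26 | 1-[6-(benzyloxy)-2-hydroxy-4-methoxy-5-methyl-3-{[2,4,6-tris(benzyloxy)-3-bromo-5-methylphenyl]methyl}phenyl]butan-1-one | CCCC(=O)c1c(O)c(Cc2c(OCc3ccccc3)c(Br)c(OCc3ccccc3)c(C)c2OCc2ccccc2)c(OC)c(C)c1OCc1ccccc1 | intermediate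
27 | 1-[6-(benzyloxy)-3-{[2,4,6-tris(benzyloxy)-3-(1-ethoxyethenyl)-5-methylphenyl]methyl}-2-hydroxy-4-methoxy-5-methylphenyl]butan-1-one | CCCC(=O)c1c(O)c(Cc2c(OCc3ccccc3)c(C(=C)OCC)c(OCc3ccccc3)c(C)c2OCc2ccccc2)c(OC)c(C)c1OCc1ccccc1 | intermediate (not isolated)
28 | 1-[3-{[3-acetyl-2,4,6-tris(benzyloxy)-5-methylphenyl]methyl}-6-(benzyloxy)-2-hydroxy-4-methoxy-5-methylphenyl]butan-1-one | CCCC(=O)c1c(O)c(Cc2c(OCc3ccccc3)c(C(C)=O)c(OCc3ccccc3)c(C)c2OCc2ccccc2)c(OC)c(C)c1OCc1ccccc1 | intermediate
29 | 1-{3-[(3-acetyl-2,4,6-trihydroxy-5-methylphenyl)methyl]-2,6-dihydroxy-4-methoxy-5-methylphenyl}butan-1-one | CCCC(=O)c1c(O)c(C)c(OC)c(Cc2c(O)c(C)c(O)c(C(C)=O)c2O)c1O | target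

**Step count and risk**

Total steps: 16. Longest linear sequence: 12 steps, from 2-methylphloroglucinol 7 (steps 4–8 and 10–16).

Steps most likely to fail:

1. Step 11 (key step). The donor-stabilised cyclobutenone may open too slowly at a temperature the ynol ether tolerates, so ketene dimerisation, decay of the ynol ether and acylation of the product phenol could outrun the (2+2) addition. Fallback: the diarylmethane is made by Friedel–Crafts chemistry on a preformed ring A, setting out from 7 and benzylic alcohol 12 and returning at target 29. Butyrylation of 7 (butyryl chloride, AlCl3, PhNO2–CH2Cl2) would give 1-(2,4,6-trihydroxy-3-methylphenyl)butan-1-one F1. Methylation of its non-chelated hydroxyl para to the ketone (Me2SO4, 1 equiv, K2CO3, acetone) would give 1-(2,6-dihydroxy-4-methoxy-3-methylphenyl)butan-1-one F2. Acid-catalysed benzylation of F2 at its only free ring carbon with alcohol 12 (TsOH cat., CH2Cl2, 0 °C) would give 1-[3-{[2,4,6-tris(benzyloxy)-3-bromo-5-methylphenyl]methyl}-2,6-dihydroxy-4-methoxy-5-methylphenyl]butan-1-one F3. Stille coupling as in step 15 would give 1-[3-{[2,4,6-tris(benzyloxy)-3-(1-ethoxyethenyl)-5-methylphenyl]methyl}-2,6-dihydroxy-4-methoxy-5-methylphenyl]butan-1-one F4, hydrolysed in the same flask to 1-[3-{[3-acetyl-2,4,6-tris(benzyloxy)-5-methylphenyl]methyl}-2,6-dihydroxy-4-methoxy-5-methylphenyl]butan-1-one F5. Hydrogenolysis as in step 16 then gives 29.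

2. Step 10. Ionisation or base-induced decomposition of the labile benzylic bromide, and base-induced propargyl-to-allenyl isomerisation of the product, may compete with C-alkylation of the acetylide. Fallback: the bond is made by palladium catalysis without a free carbanion, setting out from 17 and 13 and returning at 18. Lithium methoxyacetylide 17 is quenched with Bu3SnCl to give tributyl(methoxyethynyl)stannane F6, which is coupled with bromide 13 under Pd(PPh3)4 (zerovalent palladium) in THF at 50 °C to give 18.

3. Step 15. Oxidative addition at the electron-rich aryl bromide flanked by two benzyloxy groups may be slow, so protodebromination and loss of the stannane could dominate. Fallback: the acetyl group is introduced by electrophilic substitution after deprotection, setting out from 26 and returning at 29. Hydrogenolysis of 26 (H2, Pd/C, NaOAc, EtOAc–MeOH) would remove the four benzyl groups and the bromine together to give 1-{2,6-dihydroxy-4-methoxy-3-methyl-5-[(2,4,6-trihydroxy-3-methylphenyl)methyl]phenyl}butan-1-one F7. C-Acetylation of F7 at position 5 of ring B, its only unsubstituted ring carbon (Ac2O, BF3·OEt2, rt; then brief K2CO3/MeOH to cleave aryl acetates), gives 29.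

**Further compounds**

F1 | step 11 | 1-(2,4,6-trihydroxy-3-methylphenyl)butan-1-one | CCCC(=O)c1c(O)c(C)c(O)cc1O
F2 | step 11 | 1-(2,6-dihydroxy-4-methoxy-3-methylphenyl)butan-1-one | CCCC(=O)c1c(O)c(C)c(OC)cc1O
F3 | step 11 | 1-[3-{[2,4,6-tris(benzyloxy)-3-bromo-5-methylphenyl]methyl}-2,6-dihydroxy-4-methoxy-5-methylphenyl]butan-1-one | CCCC(=O)c1c(O)c(Cc2c(OCc3ccccc3)c(Br)c(OCc3ccccc3)c(C)c2OCc2ccccc2)c(OC)c(C)c1O
F4 | step 11 | 1-[3-{[2,4,6-tris(benzyloxy)-3-(1-ethoxyethenyl)-5-methylphenyl]methyl}-2,6-dihydroxy-4-methoxy-5-methylphenyl]butan-1-one | CCCC(=O)c1c(O)c(Cc2c(OCc3ccccc3)c(C(=C)OCC)c(OCc3ccccc3)c(C)c2OCc2ccccc2)c(OC)c(C)c1O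
F5 | step 11 | 1-[3-{[3-acetyl-2,4,6-tris(benzyloxy)-5-methylphenyl]methyl}-2,6-dihydroxy-4-methoxy-5-methylphenyl]butan-1-one | CCCC(=O)c1c(O)c(Cc2c(OCc3ccccc3)c(C(C)=O)c(OCc3ccccc3)c(C)c2OCc2ccccc2)c(OC)c(C)c1O
F6 | step 10 | tributyl(methoxyethynyl)stannane | CCCC[Sn](CCCC)(CCCC)C#COC
F7 | step 15 | 1-{2,6-dihydroxy-4-methoxy-3-methyl-5-[(2,4,6-trihydroxy-3-methylphenyl)methyl]phenyl}butan-1-one | CCCC(=O)c1c(O)c(Cc2c(O)cc(O)c(C)c2O)c(OC)c(C)c1O
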